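The easy step was to multiply each flask's L charge by its time, giving a charge-time (the reduced time of second-order kinetics), and to see whether Q follows it.

| flask | L | D | remark | time |
|---|---|---|---|---|
| zeta | 1 M | 1.2 equiv | run made earlier |  |
| gamma | 2.2 M | 1.2 equiv | run made earlier |  |
| Thursday's | 1.5 M | 1.20 equiv |  | 2.5 d |
| Saturday's | 1.5 M | 1.20 equiv |  | 4.0 d |

- zeta (time / d: Q / %): 0.208: 27.9; 0.333: 34.3; 0.500: 38.6; 0.625: 40.6; 1.04: 42.2; 1.67: 40.1; 2.50: 37.2
- gamma (time / d: Q / %): 0.208: 38.3; 0.333: 41.3; 0.500: 41.5; 0.625: 41.2; 1.04: 37.5; 1.67: 33.2; 2.50: 29.7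

(readings scatter by 0.3 percentage points)

- percent here means L units held: one G counts as two

- which of the two there is more of at the end, counted by the L in each, Thursday's (Q / G)
- which of the two there is more of at the end, counted by the L in each, Saturday's (Q / G)
- how much Q is there at the end, in percent of the L charged: Thursday's
- how much Q is there at the end, in percent of the L charged: Saturday's

It seemed to: zeta read 37.2% at 60.0 M·h and gamma read 37.5% at 54.9 M·h, both as fractions of the L charged. So I worked in logarithms along gamma's tail. The fall of Q per tenfold rise in charge-time between gamma's last two readings came to 20 percentage points; I call this the tail slope.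

Thursday's charge-time of 90.0 M·h lay just past gamma's 88.2 M·h, where Q read 33.2%, so I reckoned Q at 33.0%. Saturday's 144 M·h lay past gamma's 132 M·h, where Q read 29.7%, so I reckoned 28.9%.

Since one G holds two L, G leads Q by L units once the L left is under 34.0% on Thursday's and 42.2% on Saturday's. Gamma's Q had dropped from 41.5% at 0.500 d, so I expected less L than that and chose G for both flasks.

The forecast gave 33.2% and 29.3%, slightly above my figures, and chose G and G, noting that “the 1 M and 2.2 M curves nearly overlap”.

Thursday's flask gave Q 33.5% against G 53.2%, and Saturday's gave Q 29.5% against G 62.9%.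

    L + D → Z + Q (k = 2.30 × 10⁻⁵ L mol⁻¹ s⁻¹)
    D + Z ⇌ X, settled at all times (K = 690 L mol⁻¹)
    L + Q → G (k = 7.80 × 10⁻⁶ L mol⁻¹ s⁻¹)

At 2.50 d in Thursday's flask, Q was made at 0.201 of the rate at which it was used up, so it was made more slowly than it went. A neighbour flask like Thursday's, read at the same time but with 0.90 M of L, has its charge-time shorter by 0.222 of a tenfold step. Reckoned by the tail slope, that is 4.4 points on top of Thursday's Q, an estimate of 37.9%, and that neighbour flask holds 38.2%.

The readings were generated by integration with constants of no real substance; the scatter is artificial.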